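**Retrosynthetic overview**
1. Last bonds: the C2–O–C15′ ester between acid half 24 and diol half 28, then one SN2 demethylation that frees the three acids.
2. Both halves diverge from one seco allylic alcohol 18 (ring A is never built): Sharpless epoxidation with L-(+)- or D-(−)-tartrate sets C13 in either sense (and C14); epoxide hydrolysis and alkoxymercuration then close ring C (C8–O) last.
3. 18 comes from ring-B diketone 14 by HWE olefination, Lombardo methylenation and DIBAL-H reduction.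
4. Key step: a one-flask three-component double Mukaiyama–Michael coupling (enone 9 + ketene silyl acetal 10 + methyl vinyl ketone 11) builds the C10 quaternary centre and C9, both new arms anti to the C5 substituent.
5. Enone 9 comes from 2-methylcyclohexenone by CBS reduction, Ireland–Claisen rearrangement (C5) and allylic oxidation. Ring order: ring B is present from the start, ring C is formed last.

Assumption: the SMILES is taken literally (H-9 cis to both ring methyls, the two halves epimeric at C13); locants from compound 16 on use labdane numbering (ring B = C5–C10, acetate arm C1–C2 on C10, dimethylacetate arm C4–C3 on C5, C11–C16 = side chain/ring C, C17 on C8, C20 on C10, primes = diol half).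

**Step 1**
Reactants: 1 2-methylcyclohex-2-en-1-one
Product: 2 (1R)-2-methylcyclohex-2-en-1-ol
Conditions: (S)-Me-CBS oxazaborolidine (10 mol%), BH3·SMe2, THF, −20 °C; MeOH quench
Reagents that add atoms: none
Why: Corey–Bakshi–Shibata reduction; with the alkenyl group as the large substituent the (S)-catalyst delivers hydride to give the (R)-allylic alcohol, the source of all absolute stereochemistry in ring B.

**Step 2**
Reactants: 2 (1R)-2-methylcyclohex-2-en-1-ol; 3 2-methylpropanoyl chloride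
Product: 4 (1R)-2-methylcyclohex-2-en-1-yl 2-methylpropanoate
Conditions: pyridine, DMAP (cat.), CH2Cl2, 0 °C to rt
Reagents that add atoms: none
Why: DMAP-catalysed acylation of a secondary allylic alcohol; no stereocentre is touched.

**Step 3**
Reactants: 4 (1R)-2-methylcyclohex-2-en-1-yl 2-methylpropanoate
Product: 7 2-methyl-2-[(1S)-2-methylcyclohex-2-en-1-yl]propanoic acid, via silyl ketene acetal 5 (not isolated), via trimethylsilyl ester 6 (not isolated)
Conditions: LiN(iPr)2, Me3SiCl, THF, −78 °C, then 60 °C; aq. HCl work-up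
Reagents that add atoms: none
Why: Ireland–Claisen rearrangement; the tetrasubstituted silyl ketene acetal has no geometry issue and rearranges suprafacially, so the CMe2CO2 group arrives at C5 on the face that carried the C–O bond (1,3-chirality transfer, giving 5S).

**Step 4**
Reactants: 7 2-methyl-2-[(1S)-2-methylcyclohex-2-en-1-yl]propanoic acid
Product: 8 methyl 2-methyl-2-[(1S)-2-methylcyclohex-2-en-1-yl]propanoate
Conditions: iodomethane, K2CO3, DMF, rt
Reagents that add atoms: iodomethane, CI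
Why: SN2 alkylation of the hindered carboxylate, which avoids acyl substitution at the neopentyl carbonyl.

**Step 5**
Reactants: 8 methyl 2-methyl-2-[(1S)-2-methylcyclohex-2-en-1-yl]propanoate
Product: 9 methyl 2-methyl-2-[(1S)-2-methyl-4-oxocyclohex-2-en-1-yl]propanoate
Conditions: Rh2(C6H10NO)4 (dirhodium tetracaprolactamate, 1 mol%), t-BuOOH, K2CO3 (cat.), CH2Cl2, rt
Reagents that add atoms: tert-butyl hydroperoxide, CC(C)(C)OO
Why: Doyle allylic oxidation; the only unhindered allylic CH2 (C8) is oxidised, giving the 3-methyl-4-substituted enone without touching C5.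

**Step 6**
Reactants: 9 methyl 2-methyl-2-[(1S)-2-methyl-4-oxocyclohex-2-en-1-yl]propanoate; 10 tert-butyl[(1-methoxyethenyl)oxy]dimethylsilane; 11 but-3-en-2-one
Product: 14 methyl 2-[(1S,2R,3R)-2-(2-methoxy-2-oxoethyl)-2-methyl-4-oxo-3-(3-oxobutyl)cyclohexyl]-2-methylpropanoate, via ring silyl enol ether 12 (not isolated), via side-chain silyl enol ether 13 (not isolated)
Conditions: HNTf2 (3 mol%), 10 (1.05 equiv), CH2Cl2, −78 °C; then 11, −78 to −40 °C; aq. HCl
Reagents that add atoms: none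
Why: Sequential Mukaiyama–Michael reactions relayed by the silyl triflimide formed in situ; the ketene acetal adds to C10 anti to the pseudoaxial C5 substituent, and enol ether 12 then attacks the vinyl ketone through C9 by axial approach, again anti to the C5 group, so the two new arms are cis to each other.

**Step 7**
Reactants: 14 methyl 2-[(1S,2R,3R)-2-(2-methoxy-2-oxoethyl)-2-methyl-4-oxo-3-(3-oxobutyl)cyclohexyl]-2-methylpropanoate; 15 triethyl phosphonoacetate
Product: 16 2,3-dimethyl 15-ethyl (5S,9R,10R,13E)-8-oxo-17-nor-2,3-secolabd-13-ene-2,3,15-trioate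
Conditions: NaH, THF, 0 °C to rt
Reagents that add atoms: none
Why: Horner–Wadsworth–Emmons olefination; only the unhindered methyl ketone reacts (the ring ketone is flanked by a tertiary and a neopentyl carbon), giving mainly the E-enoate (expected about 9:1, Z isomer removed by chromatography).

**Step 8**
Reactants: 16 2,3-dimethyl 15-ethyl (5S,9R,10R,13E)-8-oxo-17-nor-2,3-secolabd-13-ene-2,3,15-trioate
Product: 17 2,3-dimethyl 15-ethyl (5S,9S,10S,13E)-2,3-secolabda-8(17),13-diene-2,3,15-trioate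
Conditions: Zn, CH2Br2, TiCl4, THF/CH2Cl2, 0 °C to rt
Reagents that add atoms: dibromomethane, BrCBr
Why: Lombardo–Takai methylenation; the non-basic reagent converts the hindered, epimerisable C8 ketone to the exocyclic alkene and ignores esters (descriptors at C9 and C10 change by priority only).

**Step 9**
Reactants: 17 2,3-dimethyl 15-ethyl (5S,9S,10S,13E)-2,3-secolabda-8(17),13-diene-2,3,15-trioate
Product: 18 dimethyl (5S,9S,10S,13E)-15-hydroxy-2,3-secolabda-8(17),13-diene-2,3-dioate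
Conditions: iBu2AlH (2.2 equiv), CH2Cl2, −78 °C; aq. KNaC4H4O6 work-up
Reagents that add atoms: none
Why: DIBAL-H 1,2-reduction; the unhindered conjugated ethyl ester should react much faster at −78 °C than the neopentyl-type C2 and pivalate-type C3 methyl esters.

**Step 10**
Reactants: 18 dimethyl (5S,9S,10S,13E)-15-hydroxy-2,3-secolabda-8(17),13-diene-2,3-dioate
Product: 19 dimethyl (5S,9S,10S,13S,14S)-13,14-epoxy-15-hydroxy-2,3-secolabd-8(17)-ene-2,3-dioate
Conditions: Ti(OiPr)4 (10 mol%), diethyl L-(+)-tartrate (12 mol%), t-BuOOH, 4 Å molecular sieves, CH2Cl2, −20 °C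
Reagents that add atoms: tert-butyl hydroperoxide, CC(C)(C)OO
Why: Sharpless asymmetric epoxidation; reagent control with L-(+)-tartrate gives the (13S,14S)-epoxide (as geraniol gives the 2S,3S-epoxide), and the 8(17)-alkene is not an allylic alcohol and stays.

**Step 11**
Reactants: 19 dimethyl (5S,9S,10S,13S,14S)-13,14-epoxy-15-hydroxy-2,3-secolabd-8(17)-ene-2,3-dioate
Product: 20 dimethyl (5S,9S,10S,13R,14S)-13,14,15-trihydroxy-2,3-secolabd-8(17)-ene-2,3-dioate
Conditions: HClO4 (cat.), THF/H2O, 0 °C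
Reagents that add atoms: water, O
Why: Acid-catalysed epoxide hydrolysis; water opens the protonated oxirane at the tertiary carbon C13 with inversion while C14 keeps its oxygen.

**Step 12**
Reactants: 20 dimethyl (5S,9S,10S,13R,14S)-13,14,15-trihydroxy-2,3-secolabd-8(17)-ene-2,3-dioate
Product: 22 dimethyl (5S,8S,9R,10R,13R,14S)-8,13-epoxy-14,15-dihydroxy-2,3-secolabdane-2,3-dioate, via alkylmercury trifluoroacetate 21 (not isolated)
Conditions: Hg(OCOCF3)2, CH2Cl2, 0 °C; then NaBH4, aq. NaOH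
Reagents that add atoms: none
Why: Intramolecular Markovnikov alkoxymercuration–demercuration; the tertiary C13 hydroxyl, held on the axial C11 tether, can reach C8 only from the face cis to C11, so ring C closes cis-fused with the new C17 methyl on the opposite face, and no free cation is formed that could epimerise C9.

**Step 13**
Reactants: 22 dimethyl (5S,8S,9R,10R,13R,14S)-8,13-epoxy-14,15-dihydroxy-2,3-secolabdane-2,3-dioate
Product: 23 dimethyl (5S,8S,9R,10R,13R)-8,13-epoxy-2,3-secolabd-14-ene-2,3-dioate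
Conditions: PPh3, I2, imidazole, toluene, 80 °C
Reagents that add atoms: none
Why: Garegg–Samuelsson deoxygenation of the vicinal diol to the vinyl group; C13 is not involved.

**Step 14**
Reactants: 23 dimethyl (5S,8S,9R,10R,13R)-8,13-epoxy-2,3-secolabd-14-ene-2,3-dioate
Product: 24 (5S,8S,9R,10R,13R)-8,13-epoxy-3-methoxy-3-oxo-2,3-secolabd-14-en-2-oic acid
Conditions: LiOH, THF/MeOH/H2O, 40 °C; aq. HCl
Reagents that add atoms: lithium hydroxide, [Li+].[OH-]
Why: Saponification discriminates the CH2CO2Me ester from the pivalate-like CMe2CO2Me ester, which is inert to hydroxide under these conditions.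

**Step 15**
Reactants: 18 dimethyl (5S,9S,10S,13E)-15-hydroxy-2,3-secolabda-8(17),13-diene-2,3-dioate
Product: 25 dimethyl (5S,9S,10S,13R,14R)-13,14-epoxy-15-hydroxy-2,3-secolabd-8(17)-ene-2,3-dioate
Conditions: Ti(OiPr)4 (10 mol%), diethyl D-(−)-tartrate (12 mol%), t-BuOOH, 4 Å molecular sieves, CH2Cl2, −20 °C
Reagents that add atoms: tert-butyl hydroperoxide, CC(C)(C)OO
Why: Sharpless asymmetric epoxidation with the enantiomeric tartrate gives the (13R,14R)-epoxide; the ring stereocentres are too remote to override reagent control.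

**Step 16**
Reactants: 25 dimethyl (5S,9S,10S,13R,14R)-13,14-epoxy-15-hydroxy-2,3-secolabd-8(17)-ene-2,3-dioate
Product: 26 dimethyl (5S,9S,10S,13S,14R)-13,14,15-trihydroxy-2,3-secolabd-8(17)-ene-2,3-dioate
Conditions: HClO4 (cat.), THF/H2O, 0 °C
Reagents that add atoms: water, O
Why: Acid-catalysed epoxide hydrolysis with inversion at the tertiary carbon C13 sets 13S and leaves 14R, the configurations of the diol half.

**Step 17**
Reactants: 26 dimethyl (5S,9S,10S,13S,14R)-13,14,15-trihydroxy-2,3-secolabd-8(17)-ene-2,3-dioate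
Product: 28 dimethyl (5S,8S,9R,10R,13S,14R)-8,13-epoxy-14,15-dihydroxy-2,3-secolabdane-2,3-dioate, via alkylmercury trifluoroacetate 27 (not isolated)
Conditions: Hg(OCOCF3)2, CH2Cl2, 0 °C; then NaBH4, aq. NaOH
Reagents that add atoms: none
Why: Intramolecular alkoxymercuration–demercuration as in step 12; the axial C11 tether again fixes C8 (O cis to C11, methyl trans).

**Step 18**
Reactants: 24 (5S,8S,9R,10R,13R)-8,13-epoxy-3-methoxy-3-oxo-2,3-secolabd-14-en-2-oic acid; 28 dimethyl (5S,8S,9R,10R,13S,14R)-8,13-epoxy-14,15-dihydroxy-2,3-secolabdane-2,3-dioate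
Product: 29 trimethyl ester of the target (C3 and C2′ and C3′ methyl esters)
Conditions: EDC·HCl, DMAP (cat.), CH2Cl2, 0 °C to rt
Reagents that add atoms: none
Why: Steglich-type carbodiimide esterification; the primary C15′ hydroxyl is acylated in preference to the neopentyl secondary C14′ hydroxyl.

**Step 19**
Reactants: 29 trimethyl ester of the target (C3 and C2′ and C3′ methyl esters)
Product: 30 CNP0271961.3
Conditions: LiI, pyridine, 110 °C; aq. HCl
Reagents that add atoms: none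
Why: SN2 dealkylation of methyl esters by iodide; attack at O–CH3 does not depend on hindrance at the acyl carbon and is far faster than at the β-branched O–CH2 of the linking ester.

**Compound list**
1 | 2-methylcyclohex-2-en-1-one | CC1=CCCCC1=O | starting material
2 | (1R)-2-methylcyclohex-2-en-1-ol | O[C@@H]1CCCC=C1C | intermediate
3 | 2-methylpropanoyl chloride (isobutyryl chloride) | CC(C)C(=O)Cl | starting material
4 | (1R)-2-methylcyclohex-2-en-1-yl 2-methylpropanoate | CC(C)C(=O)O[C@@H]1CCCC=C1C | intermediate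
5 | trimethylsilyl ketene acetal of 4, (1R) (not isolated) | CC(C)=C(O[Si](C)(C)C)O[C@@H]1CCCC=C1C | intermediate
6 | trimethylsilyl 2-methyl-2-[(1S)-2-methylcyclohex-2-en-1-yl]propanoate (not isolated) | C[Si](C)(C)OC(=O)C(C)(C)[C@H]1CCCC=C1C | intermediate
7 | 2-methyl-2-[(1S)-2-methylcyclohex-2-en-1-yl]propanoic acid | OC(=O)C(C)(C)[C@H]1CCCC=C1C | intermediate
8 | methyl 2-methyl-2-[(1S)-2-methylcyclohex-2-en-1-yl]propanoate | COC(=O)C(C)(C)[C@H]1CCCC=C1C | intermediate
9 | methyl 2-methyl-2-[(1S)-2-methyl-4-oxocyclohex-2-en-1-yl]propanoate | COC(=O)C(C)(C)[C@H]1CCC(=O)C=C1C | intermediate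
10 | tert-butyl[(1-methoxyethenyl)oxy]dimethylsilane | C=C(OC)O[Si](C)(C)C(C)(C)C | starting material
11 | but-3-en-2-one (methyl vinyl ketone) | CC(=O)C=C | starting material
12 | methyl 2-[(1S,2R)-4-{[tert-butyl(dimethyl)silyl]oxy}-2-(2-methoxy-2-oxoethyl)-2-methylcyclohex-3-en-1-yl]-2-methylpropanoate (not isolated) | CC(C)(C)[Si](C)(C)OC1=C[C@](C)(CC(=O)OC)[C@@H](C(C)(C)C(=O)OC)CC1 | intermediate
13 | methyl 2-[(1S,2R,3R)-3-(3-{[tert-butyl(dimethyl)silyl]oxy}but-2-en-1-yl)-2-(2-methoxy-2-oxoethyl)-2-methyl-4-oxocyclohexyl]-2-methylpropanoate, enol ether E/Z mixture (not isolated) | CC(O[Si](C)(C)C(C)(C)C)=CC[C@@H]1[C@](C)(CC(=O)OC)[C@@H](C(C)(C)C(=O)OC)CCC1=O | intermediate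
14 | methyl 2-[(1S,2R,3R)-2-(2-methoxy-2-oxoethyl)-2-methyl-4-oxo-3-(3-oxobutyl)cyclohexyl]-2-methylpropanoate | CC(=O)CC[C@@H]1[C@](C)(CC(=O)OC)[C@@H](C(C)(C)C(=O)OC)CCC1=O | intermediate
15 | triethyl phosphonoacetate | CCOC(=O)CP(=O)(OCC)OCC | starting material
16 | 2,3-dimethyl 15-ethyl (5S,9R,10R,13E)-8-oxo-17-nor-2,3-secolabd-13-ene-2,3,15-trioate | CCOC(=O)/C=C(\C)CC[C@@H]1[C@](C)(CC(=O)OC)[C@@H](C(C)(C)C(=O)OC)CCC1=O | intermediate
17 | 2,3-dimethyl 15-ethyl (5S,9S,10S,13E)-2,3-secolabda-8(17),13-diene-2,3,15-trioate | CCOC(=O)/C=C(\C)CC[C@@H]1[C@](C)(CC(=O)OC)[C@@H](C(C)(C)C(=O)OC)CCC1=C | intermediate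
18 | dimethyl (5S,9S,10S,13E)-15-hydroxy-2,3-secolabda-8(17),13-diene-2,3-dioate | OC/C=C(\C)CC[C@@H]1[C@](C)(CC(=O)OC)[C@@H](C(C)(C)C(=O)OC)CCC1=C | intermediate
19 | dimethyl (5S,9S,10S,13S,14S)-13,14-epoxy-15-hydroxy-2,3-secolabd-8(17)-ene-2,3-dioate | OC[C@@H]1O[C@@]1(C)CC[C@@H]2[C@](C)(CC(=O)OC)[C@@H](C(C)(C)C(=O)OC)CCC2=C | intermediate
20 | dimethyl (5S,9S,10S,13R,14S)-13,14,15-trihydroxy-2,3-secolabd-8(17)-ene-2,3-dioate | OC[C@H](O)[C@@](O)(C)CC[C@@H]1[C@](C)(CC(=O)OC)[C@@H](C(C)(C)C(=O)OC)CCC1=C | intermediate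
21 | dimethyl (5S,8S,9R,10R,13R,14S)-8,13-epoxy-14,15-dihydroxy-17-[(trifluoroacetoxy)mercurio]-2,3-secolabdane-2,3-dioate (not isolated) | OC[C@H](O)[C@@]1(C)CC[C@@H]2[C@](C)(CC(=O)OC)[C@@H](C(C)(C)C(=O)OC)CC[C@]2(C[Hg]OC(=O)C(F)(F)F)O1 | intermediate
22 | dimethyl (5S,8S,9R,10R,13R,14S)-8,13-epoxy-14,15-dihydroxy-2,3-secolabdane-2,3-dioate | OC[C@H](O)[C@@]1(C)CC[C@@H]2[C@](C)(CC(=O)OC)[C@@H](C(C)(C)C(=O)OC)CC[C@]2(C)O1 | intermediate
23 | dimethyl (5S,8S,9R,10R,13R)-8,13-epoxy-2,3-secolabd-14-ene-2,3-dioate | C=C[C@@]1(C)CC[C@@H]2[C@](C)(CC(=O)OC)[C@@H](C(C)(C)C(=O)OC)CC[C@]2(C)O1 | intermediate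
24 | (5S,8S,9R,10R,13R)-8,13-epoxy-3-methoxy-3-oxo-2,3-secolabd-14-en-2-oic acid | C=C[C@@]1(C)CC[C@@H]2[C@](C)(CC(=O)O)[C@@H](C(C)(C)C(=O)OC)CC[C@]2(C)O1 | intermediate
25 | dimethyl (5S,9S,10S,13R,14R)-13,14-epoxy-15-hydroxy-2,3-secolabd-8(17)-ene-2,3-dioate | OC[C@H]1O[C@]1(C)CC[C@@H]2[C@](C)(CC(=O)OC)[C@@H](C(C)(C)C(=O)OC)CCC2=C | intermediate
26 | dimethyl (5S,9S,10S,13S,14R)-13,14,15-trihydroxy-2,3-secolabd-8(17)-ene-2,3-dioate | OC[C@@H](O)[C@](O)(C)CC[C@@H]1[C@](C)(CC(=O)OC)[C@@H](C(C)(C)C(=O)OC)CCC1=C | intermediate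
27 | dimethyl (5S,8S,9R,10R,13S,14R)-8,13-epoxy-14,15-dihydroxy-17-[(trifluoroacetoxy)mercurio]-2,3-secolabdane-2,3-dioate (not isolated) | OC[C@@H](O)[C@]1(C)CC[C@@H]2[C@](C)(CC(=O)OC)[C@@H](C(C)(C)C(=O)OC)CC[C@]2(C[Hg]OC(=O)C(F)(F)F)O1 | intermediate
28 | dimethyl (5S,8S,9R,10R,13S,14R)-8,13-epoxy-14,15-dihydroxy-2,3-secolabdane-2,3-dioate | OC[C@@H](O)[C@]1(C)CC[C@@H]2[C@](C)(CC(=O)OC)[C@@H](C(C)(C)C(=O)OC)CC[C@]2(C)O1 | intermediate
29 | trimethyl ester of the target: 28 acylated on O-15′ by the C2 carboxyl of 24 (5S,8S,9R,10R,13R; 5′S,8′S,9′R,10′R,13′S,14′R) | C=C[C@@]1(C)CC[C@@H]2[C@](C)(CC(=O)OC[C@@H](O)[C@]3(C)CC[C@@H]4[C@](C)(CC(=O)OC)[C@@H](C(C)(C)C(=O)OC)CC[C@]4(C)O3)[C@@H](C(C)(C)C(=O)OC)CC[C@]2(C)O1 | intermediate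
30 | CNP0271961.3: (5S,8S,9R,10R,13R)-8,13-epoxy-2,3-secolabd-14-ene-2,3-dioic acid esterified at C2 with O-15′ of (5′S,8′S,9′R,10′R,13′S,14′R)-8′,13′-epoxy-14′,15′-dihydroxy-2′,3′-secolabdane-2′,3′-dioic acid | C=C[C@@]1(C)CC[C@@H]2[C@](C)(CC(=O)OC[C@@H](O)[C@]3(C)CC[C@@H]4[C@](C)(CC(=O)O)[C@@H](C(C)(C)C(=O)O)CC[C@]4(C)O3)[C@@H](C(C)(C)C(=O)O)CC[C@]2(C)O1 | target

**Step count and risk**
Total: 19 steps. Longest linear sequence: 16 steps (steps 1–14, then 18 and 19).

The three steps most likely to fail are steps 6, 9 and 19.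

Step 6 (double Michael on a crowded enone in one flask). The fallback sets out from 9 and returns at 14, replacing the silyl-triflimide relay by organocopper chemistry and a later oxidative unmasking. CH2=CHCH2MgBr/CuBr·SMe2/LiCl with Me3SiCl (THF, −78 °C) adds an allyl group to C10 anti to the C5 substituent and gives the allyl trimethylsilyl enol ether F1. TiCl4-mediated Mukaiyama–Michael addition of F1 to 11 gives the allyl diketone F2. RuCl3 (cat.)/NaIO4 cleaves the terminal alkene to the acetic acid arm, giving the keto acid F3, and iodomethane/K2CO3 then gives 14.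

Step 9 (DIBAL-H must spare the C2 methyl ester). The fallback sets out from 14 and returns at 18, replacing hydride discrimination by an orthogonal ester. Olefination of 14 with 2-(trimethylsilyl)ethyl diethylphosphonoacetate/NaH gives the silylethyl enoate F4, and Zn/CH2Br2/TiCl4 gives the methylidene silylethyl enoate F5. Bu4NF frees only the side-chain carboxyl to give the unsaturated acid F6. Isobutyl chloroformate/N-methylmorpholine followed by NaBH4 reduces the mixed anhydride to 18, since borohydride leaves methyl esters alone.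

Step 19 (three methyl esters, two of them pivalate-like, must go while the linking ester stays). The fallback sets out from 23 and 28 and returns at 30; the halves are demethylated before they are joined, and an anhydride and allyl esters are used instead. 23 with LiI/pyridine gives the diacid F7, which Ac2O (80 °C) closes to the seven-membered anhydride F8. 28 with LiI/pyridine gives the diol diacid F9, and allyl bromide/KHCO3/DMF gives the diallyl ester F10. With DMAP/Et3N the primary hydroxyl of F10 opens F8 at its unhindered CH2–C=O carbonyl, giving the monoacid diallyl ester F11 with the linking ester and the free C3 acid formed together. Pd(PPh3)4/morpholine removes both allyl groups to give 30.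

**Further compounds**
F1 | step 6 | methyl 2-methyl-2-[(1S,2R)-2-methyl-2-(prop-2-en-1-yl)-4-[(trimethylsilyl)oxy]cyclohex-3-en-1-yl]propanoate | C[Si](C)(C)OC1=C[C@](C)(CC=C)[C@@H](C(C)(C)C(=O)OC)CC1
F2 | step 6 | methyl 2-methyl-2-[(1S,2R,3R)-2-methyl-4-oxo-3-(3-oxobutyl)-2-(prop-2-en-1-yl)cyclohexyl]propanoate | CC(=O)CC[C@@H]1[C@](C)(CC=C)[C@@H](C(C)(C)C(=O)OC)CCC1=O
F3 | step 6 | 2-[(1R,2R,6S)-6-(1-methoxy-2-methyl-1-oxopropan-2-yl)-1-methyl-3-oxo-2-(3-oxobutyl)cyclohexyl]acetic acid | CC(=O)CC[C@@H]1[C@](C)(CC(=O)O)[C@@H](C(C)(C)C(=O)OC)CCC1=O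
F4 | step 9 | 2,3-dimethyl 15-[2-(trimethylsilyl)ethyl] (5S,9R,10R,13E)-8-oxo-17-nor-2,3-secolabd-13-ene-2,3,15-trioate | C[Si](C)(C)CCOC(=O)/C=C(\C)CC[C@@H]1[C@](C)(CC(=O)OC)[C@@H](C(C)(C)C(=O)OC)CCC1=O
F5 | step 9 | 2,3-dimethyl 15-[2-(trimethylsilyl)ethyl] (5S,9S,10S,13E)-2,3-secolabda-8(17),13-diene-2,3,15-trioate | C[Si](C)(C)CCOC(=O)/C=C(\C)CC[C@@H]1[C@](C)(CC(=O)OC)[C@@H](C(C)(C)C(=O)OC)CCC1=C
F6 | step 9 | (5S,9S,10S,13E)-2,3-dimethoxy-2,3-dioxo-2,3-secolabda-8(17),13-dien-15-oic acid | OC(=O)/C=C(\C)CC[C@@H]1[C@](C)(CC(=O)OC)[C@@H](C(C)(C)C(=O)OC)CCC1=C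
F7 | step 19 | (5S,8S,9R,10R,13R)-8,13-epoxy-2,3-secolabd-14-ene-2,3-dioic acid | C=C[C@@]1(C)CC[C@@H]2[C@](C)(CC(=O)O)[C@@H](C(C)(C)C(=O)O)CC[C@]2(C)O1
F8 | step 19 | seven-membered cyclic 2,3-anhydride of F7 (5S,8S,9R,10R,13R) | C=C[C@@]1(C)CC[C@@H]2[C@]3(C)CC(=O)OC(=O)C(C)(C)[C@H]3CC[C@]2(C)O1
F9 | step 19 | (5S,8S,9R,10R,13S,14R)-8,13-epoxy-14,15-dihydroxy-2,3-secolabdane-2,3-dioic acid | OC[C@@H](O)[C@]1(C)CC[C@@H]2[C@](C)(CC(=O)O)[C@@H](C(C)(C)C(=O)O)CC[C@]2(C)O1
F10 | step 19 | di(prop-2-en-1-yl) (5S,8S,9R,10R,13S,14R)-8,13-epoxy-14,15-dihydroxy-2,3-secolabdane-2,3-dioate | OC[C@@H](O)[C@]1(C)CC[C@@H]2[C@](C)(CC(=O)OCC=C)[C@@H](C(C)(C)C(=O)OCC=C)CC[C@]2(C)O1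
F11 | step 19 | target carrying prop-2-en-1-yl esters on C2′ and C3′ (C3 acid free) | C=C[C@@]1(C)CC[C@@H]2[C@](C)(CC(=O)OC[C@@H](O)[C@]3(C)CC[C@@H]4[C@](C)(CC(=O)OCC=C)[C@@H](C(C)(C)C(=O)OCC=C)CC[C@]4(C)O3)[C@@H](C(C)(C)C(=O)O)CC[C@]2(C)O1
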